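## Structural features

Macrocarpal N is a 1,10-seco-aromadendrane bearing an isopentyl-diformylphloroglucinol unit. Numbered on the parent skeleton, a cyclopentanone (C1 carbonyl, C2 and C3 methylenes, quaternary C4, methine C5) carries at C5 a cis-1,2-disubstituted gem-dimethylcyclopropane (C6, C7, C11), whose C7 bears the 3-oxobutyl chain C8–C10. C4 carries a methyl group and the benzylic carbon C9', which holds an isobutyl group and the 2,4,6-trihydroxy-3,5-diformylphenyl ring. The rings are joined only by single bonds (C5–C6, C4–C9', C9'–aryl), so no ring enforces their mutual configuration. The five stereocentres form one chain C7–C6–C5–C4–C9': C6 and C7 are cis on the cyclopropane, the cyclopropyl group on C5 is cis to the C4 methyl group (trans to the bulky C9' substituent), and the quaternary C4 sits between two tertiary centres. Fragile elements are the electron-rich trihydroxy dialdehyde, the two enolisable ketones (C5 is epimerisable, being α to C1) and the cyclopropane toward strong acid. The real difficulty is the quaternary C4 with its vicinal benzylic C9' on a hexasubstituted arene, and their absolute relation to the cyclopropane. Two features are exploited. C6, C7, C11 and the chain are (+)-2-carene after cleavage of its C=C bond, the aldehyde carbon being C5. The ring C1(=O)–C5–C4 with C3–C2 is a 4-pentenal in disguise, so C4–C5 can be formed by a Claisen rearrangement in which C9', held by A(1,3) strain across a (Z)-C3=C4 olefin, directs the new bond at C4 while C5 is left to equilibration.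

## Logic of the disconnections

17 to 16: the two aryl–CHO bonds are cut. The dialdehyde triphenol is the most fragile part and tolerates none of the organometallic, hydride or transition-metal steps, so it is made last. The gain is a symmetric, highly nucleophilic arene with only two free positions. The forward step must formylate the arene twice without touching two ketones and without strong acid.

16 to 15: the three O–CH2Ph bonds are cut. The phenols must be masked as identical, base- and metal-stable ethers. The forward step must remove them without opening the cyclopropane, which points to hydrogenolysis.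

15 to 13 (through 14): the ring bond C1–C2 is cut. A cyclopentanone with one unsubstituted α-methylene is the product of hydroacylation of a 4-pentenal, so the ring becomes an open-chain aldehyde plus a vinyl group on C4. C5 need not be controlled earlier, because it is α to C1 and can be equilibrated. The forward step demands that alkene insertion outrun decarbonylation.

13 to 12: the bond C4–C5 is cut. This is the key disconnection: it removes the quaternary centre and reduces the union of the two halves to an ether, and the [3,3] array places C1 at the aldehyde oxidation level and leaves C3=C2 as the vinyl group. The forward step must select one face of C4. This requires the C3=C4 olefin of 12 to be (Z), so that C9' controls the face through A(1,3) strain.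

12 to 8 and 11: the C1–O bond is cut. This is the convergent point. The forward coupling must retain both olefin geometries and run below the temperature of the rearrangement, so that the base is removed before the aldehyde appears.

11 to 10 to 9: the C1=C5 bond is cut, then C5 and C10 are reconnected as the ring olefin of 9. C6, C7 and C11, with their cis relationship and absolute configuration, are bought. The forward steps demand clean ozonolysis and an aldehyde-selective olefination beside a methyl ketone.

8 to 7 to 6 to 5: C2 is returned to the ester level, then the C4–CH3 bond and the C3–C2 bond are cut. Syn addition of methyl and hydrogen across an alkyne is the reliable way to the (Z)-trisubstituted olefin with C9' and C2 cis. The forward step demands low-temperature addition and quench.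

5 to 4 to 2 and 3, and 2 to 1: one O–benzyl bond and then the aryl–C9' bond are cut. A propargylic substitution attaches the arene, sets C9' by catalysis from a racemic ester and leaves the alkyne as the handle for C4, C3 and C2. The forward step demands enantiocontrol with an aliphatic propargylic ester.

## Other disconnections considered

Alternative 1: the first that comes to mind. The C1 and C10 carbonyl carbons are rejoined as the tetrasubstituted C1=C10 olefin of the aromadendrene-type tricycle A1, and the forward key step is oxidative cleavage (ozonolysis) of A1. The chosen plan is preferred on three grounds. The seven-membered ring and its tetrasubstituted olefin would be built with full stereocontrol only to be cut. A1 still needs the C4–C9' bond, which would be formed intermolecularly at a trisubstituted olefin with no closed transition state to fix either the C4 face or C9'. The cleavage of a hindered tetrasubstituted olefin would have to be done beside an ozone-sensitive, electron-rich arene, which adds protection steps.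

Alternative 2: the C4–C9' bond is cut within a [3,3] array anchored at C1. The forward sequence is 1,2-addition of a 1,1-dimethyl-3-arylallyl metal to enone A2, then anionic oxy-Cope rearrangement of the alkoxide of A3, which would give the C1 ketone, C4 and C9' in one event. It is shorter on paper, but two structural points speak against it. In the chair array the aryl group of an (E)-styryl unit lies between C3 and the C4 methyl group, which leads to the C9' epimer of 17. The arrangement needed for 17 puts the aryl group against the cyclopropyl substituent on C5 ((Z)-olefin, chair) or eclipsed with the methyl group (boat). In addition, the carbonyl faces of A2 are flanked by the near-equivalent CH2R on C7 and CH3 on C11, so the C1 carbinol that relays all chirality cannot be set by the substrate.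

Alternative 3: the C4–C5 bond is cut as a carbene C–H insertion. The forward step is a dirhodium-catalysed 1,5-insertion of the α-diazo ketone A4 into the tertiary C4–H bond with retention, which would turn an acyclic C4(H)/C9' pair into the quaternary centre while closing the ring. The chosen plan is preferred because the carbene carbon of A4 carries the cyclopropyl group, and cyclopropyl carbenoids are prone to ring expansion to cyclobutenes. The acyclic vicinal pair would also have to be made separately and then carried through a diazo transfer, which costs more steps than the ether union.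

Key step: step 10

Remark: commercial (+)-2-carene is taken as the (1S,6R) enantiomer, which maps onto C6/C7 of the target. Racemic 1 is used because step 2 is stereoconvergent.

## Steps

Step 1
Reactants: 1 rac-5-methylhex-1-yn-3-ol
Product: 2 rac-5-methylhex-1-yn-3-yl 2,3,4,5,6-pentafluorobenzoate
Conditions: C6F5COCl, Et3N, DMAP (cat.), CH2Cl2, 0 °C to rt
Reagents that add atoms: pentafluorobenzoyl chloride, O=C(Cl)c1c(F)c(F)c(F)c(F)c1F
Why: Acylation of a secondary propargylic alcohol under nucleophilic catalysis; the electron-poor benzoate is the leaving group needed for copper allenylidene formation in step 2, and no stereocentre is set.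

Step 2
Reactants: 2 rac-5-methylhex-1-yn-3-yl 2,3,4,5,6-pentafluorobenzoate; 3 3,5-bis(benzyloxy)phenol
Product: 4 3,5-bis(benzyloxy)-2-[(3S)-5-methylhex-1-yn-3-yl]phenol
Conditions: Cu(OTf)2 (5 mol %), chiral tridentate P,N,N ketimine ligand (6 mol %, enantiomer leading to S), i-Pr2NEt, MeOH, −20 °C
Reagents that add atoms: none
Why: Copper-catalysed enantioselective propargylic Friedel–Crafts alkylation: the copper acetylide of 2 ionises to a copper allenylidene, whose γ-carbon is attacked by the ring carbon of the phenol inside the chiral pocket, so both enantiomers of 2 converge on (S)-C9'. Ortho and para attack lead to the same compound after step 3.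

Step 3
Reactants: 4 3,5-bis(benzyloxy)-2-[(3S)-5-methylhex-1-yn-3-yl]phenol
Product: 5 1,3,5-tris(benzyloxy)-2-[(3S)-5-methylhex-1-yn-3-yl]benzene
Conditions: BnBr, K2CO3, DMF, rt
Reagents that add atoms: benzyl bromide, BrCc1ccccc1
Why: Williamson etherification; it makes the three oxygen substituents identical and removes the acidic phenol before the organometallic and copper steps.

Step 4
Reactants: 5 1,3,5-tris(benzyloxy)-2-[(3S)-5-methylhex-1-yn-3-yl]benzene
Product: 6 methyl (4S)-6-methyl-4-[2,4,6-tris(benzyloxy)phenyl]hept-2-ynoate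
Conditions: n-BuLi, THF, −78 °C; then ClCO2Me, −78 to 0 °C
Reagents that add atoms: methyl chloroformate, COC(=O)Cl
Why: Deprotonation of the terminal alkyne, far more acidic than the C9'–H bond, and C-acylation with the chloroformate install C2; C9' is untouched.

Step 5
Reactants: 6 methyl (4S)-6-methyl-4-[2,4,6-tris(benzyloxy)phenyl]hept-2-ynoate
Product: 7 methyl (2Z,4S)-3,6-dimethyl-4-[2,4,6-tris(benzyloxy)phenyl]hept-2-enoate
Conditions: Me2CuLi (from MeLi and CuI), THF, −78 °C; MeOH then aq NH4Cl at −78 °C
Reagents that add atoms: lithium dimethylcuprate, [Li+].C[Cu-]C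
Why: syn-Carbocupration of the ynoate (conjugate addition of a Gilman cuprate) and protonation of the alkenylcopper with retention place CH3 and H cis, hence C9' and the ester cis. This is the (Z)-olefin that step 10 needs, and the cold quench prevents equilibration through the allenoate.

Step 6
Reactants: 7 methyl (2Z,4S)-3,6-dimethyl-4-[2,4,6-tris(benzyloxy)phenyl]hept-2-enoate
Product: 8 (2Z,4S)-3,6-dimethyl-4-[2,4,6-tris(benzyloxy)phenyl]hept-2-en-1-ol
Conditions: i-Bu2AlH, CH2Cl2, −78 to −20 °C; aq potassium sodium tartrate
Reagents that add atoms: none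
Why: 1,2-Reduction of the enoate by the aluminium hydride gives the allylic alcohol without change of olefin geometry and without loss of benzyl ethers.

Step 7
Reactants: 9 (+)-2-carene, (1S,6R)-3,7,7-trimethylbicyclo[4.1.0]hept-2-ene
Product: 10 (1S,3R)-2,2-dimethyl-3-(3-oxobutyl)cyclopropane-1-carbaldehyde
Conditions: O3, CH2Cl2–MeOH, −78 °C; then Me2S, −78 °C to rt
Reagents that add atoms: ozone, [O-][O+]=O
Why: Ozonolysis with reductive work-up cleaves the only C=C bond; both cyclopropane stereocentres and their cis relationship pass unchanged into C6 and C7, and the former olefinic CH becomes the aldehyde carbon that ends as C5.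

Step 8
Reactants: 10 (1S,3R)-2,2-dimethyl-3-(3-oxobutyl)cyclopropane-1-carbaldehyde
Product: 11 4-[(1R,3R)-3-[(E)-2-iodoethenyl]-2,2-dimethylcyclopropyl]butan-2-one
Conditions: CrCl2, CHI3, THF–1,4-dioxane, 0 °C to rt
Reagents that add atoms: iodoform, IC(I)I
Why: Takai olefination: the geminal dichromium carbenoid adds to the aldehyde far faster than to the methyl ketone and gives the (E)-vinyl iodide. The medium is not basic, so the cis-cyclopropane carbaldehyde should not epimerise.

Step 9
Reactants: 8 (2Z,4S)-3,6-dimethyl-4-[2,4,6-tris(benzyloxy)phenyl]hept-2-en-1-ol; 11 4-[(1R,3R)-3-[(E)-2-iodoethenyl]-2,2-dimethylcyclopropyl]butan-2-one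
Product: 12 4-[(1R,3R)-3-[(E)-2-[[(2Z,4S)-3,6-dimethyl-4-[2,4,6-tris(benzyloxy)phenyl]hept-2-en-1-yl]oxy]ethenyl]-2,2-dimethylcyclopropyl]butan-2-one
Conditions: CuI (10 mol %), 3,4,7,8-tetramethyl-1,10-phenanthroline (20 mol %), Cs2CO3, toluene, 80 °C
Reagents that add atoms: none
Why: Ullmann-type copper-catalysed O-vinylation of a primary allylic alcohol with a vinyl iodide proceeds with retention of both olefin geometries. At 80 °C the [3,3] shift has barely begun, so the ether can be freed from base before the aldehyde forms.

Step 10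
Reactants: 12 4-[(1R,3R)-3-[(E)-2-[[(2Z,4S)-3,6-dimethyl-4-[2,4,6-tris(benzyloxy)phenyl]hept-2-en-1-yl]oxy]ethenyl]-2,2-dimethylcyclopropyl]butan-2-one
Product: 13 (2S,3R,4S)-2-[(1R,3R)-2,2-dimethyl-3-(3-oxobutyl)cyclopropyl]-3-ethenyl-3,6-dimethyl-4-[2,4,6-tris(benzyloxy)phenyl]heptanal
Conditions: toluene (0.05 M, degassed), BHT (trace), base-washed sealed tube, 120 °C
Reagents that add atoms: none
Why: Concerted suprafacial [3,3]-sigmatropic shift (aliphatic Claisen rearrangement) through a chair array O–C1=C5···C4=C3–C2 that breaks O–C2 and forms C4–C5; the closest known reaction type is the Claisen rearrangement of γ,γ-disubstituted allyl vinyl ethers prepared by copper-catalysed O-vinylation, which gives aldehydes with β-quaternary carbons. No ring is closed here; the product is the 4-pentenal that step 11 closes. C4 is controlled by C9': across the (Z)-olefin, A(1,3) strain with C2 holds the C9'–H bond in the olefin plane, so the aryl and isobutyl groups shield opposite faces and C5 should bond anti to the much larger 2,4,6-tris(benzyloxy)phenyl group, which for (9'S) gives (4R). C5 is set by the (E)-enol ether in the chair as the epimer of the target, which is of no consequence because C5 is equilibrated in step 11. The step needs face selectivity at C4 and a [3,3] shift faster than the homodienyl 1,5-hydrogen shift of the cis-alkyl vinylcyclopropane. The first is secured by the olefin geometry fixed in step 5 and the size gap between the aryl group and CH2, the second by holding the bath at 120 °C and excluding acid and base.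

Step 11
Reactants: 13 (2S,3R,4S)-2-[(1R,3R)-2,2-dimethyl-3-(3-oxobutyl)cyclopropyl]-3-ethenyl-3,6-dimethyl-4-[2,4,6-tris(benzyloxy)phenyl]heptanal
Product: 15 (2R,3R)-2-[(1R,3R)-2,2-dimethyl-3-(3-oxobutyl)cyclopropyl]-3-methyl-3-[(1S)-3-methyl-1-[2,4,6-tris(benzyloxy)phenyl]butyl]cyclopentan-1-one, via cis-cyclopentanone 14 (not isolated)
Conditions: [Rh(nbd)(dppe)]BF4 (5 mol %, activated with H2, then Ar), CH2Cl2, rt; then DBU (0.3 equiv), rt
Reagents that add atoms: none
Why: Intramolecular hydroacylation of a 4-pentenal: aldehyde C–H oxidative addition to the cationic monovalent rhodium diphosphine, anti-Markovnikov insertion of the terminal vinyl group to a six-membered acyl rhodacycle and reductive elimination close C1–C2, helped by the quaternary C4. DBU then equilibrates the enolisable C5 so that the cyclopropyl group lies trans to the large C4 substituent, as in 17.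

Step 12
Reactants: 15 (2R,3R)-2-[(1R,3R)-2,2-dimethyl-3-(3-oxobutyl)cyclopropyl]-3-methyl-3-[(1S)-3-methyl-1-[2,4,6-tris(benzyloxy)phenyl]butyl]cyclopentan-1-one
Product: 16 (2R,3R)-2-[(1R,3R)-2,2-dimethyl-3-(3-oxobutyl)cyclopropyl]-3-methyl-3-[(1S)-3-methyl-1-(2,4,6-trihydroxyphenyl)butyl]cyclopentan-1-one
Conditions: H2 (1 atm), 10% Pd/C, EtOAc–MeOH, rt, exclusion of air
Reagents that add atoms: none
Why: Hydrogenolysis of the three benzyl ethers; dialkyl ketones and the non-activated cyclopropane should be inert under one atmosphere of hydrogen at room temperature.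

Step 13
Reactants: 16 (2R,3R)-2-[(1R,3R)-2,2-dimethyl-3-(3-oxobutyl)cyclopropyl]-3-methyl-3-[(1S)-3-methyl-1-(2,4,6-trihydroxyphenyl)butyl]cyclopentan-1-one
Product: 17 Macrocarpal N, 2,4,6-trihydroxy-5-[(1S)-1-[(1R,2R)-2-[(1R,3R)-2,2-dimethyl-3-(3-oxobutyl)cyclopropyl]-1-methyl-3-oxocyclopentyl]-3-methylbutyl]benzene-1,3-dicarbaldehyde
Conditions: POCl3 (3 equiv), DMF, MeCN, 0 °C to rt; then aq NaOAc, rt
Reagents that add atoms: N,N-dimethylformamide, CN(C)C=O; water, O
Why: Vilsmeier–Haack formylation: the phloroglucinol ring is nucleophilic enough to react twice with the chloroiminium salt at 0 °C to room temperature at its only two free positions, conditions under which simple ketones are not expected to be chloroformylated. Buffered hydrolysis releases the dialdehyde without strong acid near the cyclopropane.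

## Compound list

1 | rac-5-methylhex-1-yn-3-ol | C#CC(O)CC(C)C | starting material
2 | rac-5-methylhex-1-yn-3-yl 2,3,4,5,6-pentafluorobenzoate | C#CC(CC(C)C)OC(=O)c1c(F)c(F)c(F)c(F)c1F | intermediate
3 | 3,5-bis(benzyloxy)phenol | Oc1cc(OCc2ccccc2)cc(OCc2ccccc2)c1 | starting material
4 | 3,5-bis(benzyloxy)-2-[(3S)-5-methylhex-1-yn-3-yl]phenol | C#C[C@H](CC(C)C)c1c(O)cc(OCc2ccccc2)cc1OCc1ccccc1 | intermediate
5 | 1,3,5-tris(benzyloxy)-2-[(3S)-5-methylhex-1-yn-3-yl]benzene | C#C[C@H](CC(C)C)c1c(OCc2ccccc2)cc(OCc2ccccc2)cc1OCc1ccccc1 | intermediate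
6 | methyl (4S)-6-methyl-4-[2,4,6-tris(benzyloxy)phenyl]hept-2-ynoate | COC(=O)C#C[C@H](CC(C)C)c1c(OCc2ccccc2)cc(OCc2ccccc2)cc1OCc1ccccc1 | intermediate
7 | methyl (2Z,4S)-3,6-dimethyl-4-[2,4,6-tris(benzyloxy)phenyl]hept-2-enoate | COC(=O)/C=C(/C)[C@H](CC(C)C)c1c(OCc2ccccc2)cc(OCc2ccccc2)cc1OCc1ccccc1 | intermediate
8 | (2Z,4S)-3,6-dimethyl-4-[2,4,6-tris(benzyloxy)phenyl]hept-2-en-1-ol | OC/C=C(/C)[C@H](CC(C)C)c1c(OCc2ccccc2)cc(OCc2ccccc2)cc1OCc1ccccc1 | intermediate
9 | (+)-2-carene, (1S,6R)-3,7,7-trimethylbicyclo[4.1.0]hept-2-ene | CC1=C[C@H]2[C@@H](CC1)C2(C)C | starting material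
10 | (1S,3R)-2,2-dimethyl-3-(3-oxobutyl)cyclopropane-1-carbaldehyde | CC(=O)CC[C@@H]1[C@H](C=O)C1(C)C | intermediate
11 | 4-[(1R,3R)-3-[(E)-2-iodoethenyl]-2,2-dimethylcyclopropyl]butan-2-one | CC(=O)CC[C@@H]1[C@H](/C=C/I)C1(C)C | intermediate
12 | 4-[(1R,3R)-3-[(E)-2-[[(2Z,4S)-3,6-dimethyl-4-[2,4,6-tris(benzyloxy)phenyl]hept-2-en-1-yl]oxy]ethenyl]-2,2-dimethylcyclopropyl]butan-2-one | CC(=O)CC[C@@H]1[C@H](/C=C/OC/C=C(/C)[C@H](CC(C)C)c2c(OCc3ccccc3)cc(OCc3ccccc3)cc2OCc2ccccc2)C1(C)C | intermediate
13 | (2S,3R,4S)-2-[(1R,3R)-2,2-dimethyl-3-(3-oxobutyl)cyclopropyl]-3-ethenyl-3,6-dimethyl-4-[2,4,6-tris(benzyloxy)phenyl]heptanal | CC(=O)CC[C@@H]1[C@H]([C@H](C=O)[C@](C)(C=C)[C@H](CC(C)C)c2c(OCc3ccccc3)cc(OCc3ccccc3)cc2OCc2ccccc2)C1(C)C | intermediate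
14 | (2S,3R)-2-[(1R,3R)-2,2-dimethyl-3-(3-oxobutyl)cyclopropyl]-3-methyl-3-[(1S)-3-methyl-1-[2,4,6-tris(benzyloxy)phenyl]butyl]cyclopentan-1-one (cis-cyclopentanone) | CC(=O)CC[C@@H]1[C@H]([C@@H]2C(=O)CC[C@]2(C)[C@H](CC(C)C)c2c(OCc3ccccc3)cc(OCc3ccccc3)cc2OCc2ccccc2)C1(C)C | intermediate (not isolated)
15 | (2R,3R)-2-[(1R,3R)-2,2-dimethyl-3-(3-oxobutyl)cyclopropyl]-3-methyl-3-[(1S)-3-methyl-1-[2,4,6-tris(benzyloxy)phenyl]butyl]cyclopentan-1-one | CC(=O)CC[C@@H]1[C@H]([C@H]2C(=O)CC[C@]2(C)[C@H](CC(C)C)c2c(OCc3ccccc3)cc(OCc3ccccc3)cc2OCc2ccccc2)C1(C)C | intermediate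
16 | (2R,3R)-2-[(1R,3R)-2,2-dimethyl-3-(3-oxobutyl)cyclopropyl]-3-methyl-3-[(1S)-3-methyl-1-(2,4,6-trihydroxyphenyl)butyl]cyclopentan-1-one | CC(=O)CC[C@@H]1[C@H]([C@H]2C(=O)CC[C@]2(C)[C@H](CC(C)C)c2c(O)cc(O)cc2O)C1(C)C | intermediate
17 | Macrocarpal N | CC(=O)CC[C@@H]1[C@H]([C@H]2C(=O)CC[C@]2(C)[C@H](CC(C)C)c2c(O)c(C=O)c(O)c(C=O)c2O)C1(C)C | target

## Step count and least certain steps

Total step count: 13. Longest linear sequence: 11 steps (steps 1–6 and 9–13); the second branch (steps 7 and 8) joins at step 9.

Step 10 (key step). What may go wrong: the [3,3] shift at the crowded C4 terminus may be slow, so that the homodienyl 1,5-hydrogen shift of the cis-alkyl vinylcyclopropane intervenes or a higher temperature erodes the facial selectivity at C4.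

Step 2. What may go wrong: erosion of enantioselectivity and competing O-propargylation, because the aliphatic propargylic ester gives a copper allenylidene without the aryl group that usually rigidifies it. The fallback sets out from 2 and 3 and comes back at 4. The same C-alkylation run with an achiral ligand (2,2'-bipyridine) would give the racemic phenol F1, whose enantiomers are separated by preparative chromatography on a chiral stationary phase; the (S)-enantiomer is 4.

Step 11. What may go wrong: decarbonylation of the hindered acyl rhodium hydride, which deactivates the catalyst as a rhodium carbonyl, may compete with alkene insertion. The fallback sets out from 13 and comes back at 16. Nozaki–Hiyama–Kishi addition of vinyl bromide (CrCl2, NiCl2 cat., DMF), selective for the aldehyde over the methyl ketone, would give the dienol F2. Ring-closing metathesis with the second-generation Grubbs catalyst would give the cyclopentenol F3. Dess–Martin oxidation would give the cis-enone F4, and DBU its C5 epimer, the trans-enone F5. Hydrogenation over Pd/C as in step 12 would saturate C2=C3 and remove the benzyl groups to give 16.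

Step 13. What may go wrong: competitive chloroformylation of the enolisable C10 methyl ketone, or an incomplete second formylation once the first formyl group has deactivated the ring. The fallback sets out from 15 and comes back at 17. The more reactive C10 ketone would be masked as its dioxolane F6 (ethylene glycol, pyridinium tosylate). Hydrogenolysis would give the triol F7, Vilsmeier–Haack formylation the dialdehyde F8, and dilute aqueous acid would release 17.

## Further compounds

F1 | step 2 | rac-3,5-bis(benzyloxy)-2-(5-methylhex-1-yn-3-yl)phenol | C#CC(CC(C)C)c1c(O)cc(OCc2ccccc2)cc1OCc1ccccc1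
F2 | step 11 | (4S,5R,6S)-4-[(1R,3R)-2,2-dimethyl-3-(3-oxobutyl)cyclopropyl]-5-ethenyl-5,8-dimethyl-6-[2,4,6-tris(benzyloxy)phenyl]non-1-en-3-ol (both C3 epimers) | CC(=O)CC[C@@H]1[C@H]([C@H](C(O)C=C)[C@](C)(C=C)[C@H](CC(C)C)c2c(OCc3ccccc3)cc(OCc3ccccc3)cc2OCc2ccccc2)C1(C)C
F3 | step 11 | (4R,5S)-5-[(1R,3R)-2,2-dimethyl-3-(3-oxobutyl)cyclopropyl]-4-methyl-4-[(1S)-3-methyl-1-[2,4,6-tris(benzyloxy)phenyl]butyl]cyclopent-2-en-1-ol (both C1 epimers) | CC(=O)CC[C@@H]1[C@H]([C@@H]2C(O)C=C[C@]2(C)[C@H](CC(C)C)c2c(OCc3ccccc3)cc(OCc3ccccc3)cc2OCc2ccccc2)C1(C)C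
F4 | step 11 | (4R,5S)-5-[(1R,3R)-2,2-dimethyl-3-(3-oxobutyl)cyclopropyl]-4-methyl-4-[(1S)-3-methyl-1-[2,4,6-tris(benzyloxy)phenyl]butyl]cyclopent-2-en-1-one (cis-enone) | CC(=O)CC[C@@H]1[C@H]([C@@H]2C(=O)C=C[C@]2(C)[C@H](CC(C)C)c2c(OCc3ccccc3)cc(OCc3ccccc3)cc2OCc2ccccc2)C1(C)C
F5 | step 11 | (4R,5R)-5-[(1R,3R)-2,2-dimethyl-3-(3-oxobutyl)cyclopropyl]-4-methyl-4-[(1S)-3-methyl-1-[2,4,6-tris(benzyloxy)phenyl]butyl]cyclopent-2-en-1-one (trans-enone) | CC(=O)CC[C@@H]1[C@H]([C@H]2C(=O)C=C[C@]2(C)[C@H](CC(C)C)c2c(OCc3ccccc3)cc(OCc3ccccc3)cc2OCc2ccccc2)C1(C)C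
F6 | step 13 | C10 ethylene ketal of 15, (2R,3R)-2-[(1R,3R)-2,2-dimethyl-3-[2-(2-methyl-1,3-dioxolan-2-yl)ethyl]cyclopropyl]-3-methyl-3-[(1S)-3-methyl-1-[2,4,6-tris(benzyloxy)phenyl]butyl]cyclopentan-1-one | CC1(CC[C@@H]2[C@H]([C@H]3C(=O)CC[C@]3(C)[C@H](CC(C)C)c3c(OCc4ccccc4)cc(OCc4ccccc4)cc3OCc3ccccc3)C2(C)C)OCCO1
F7 | step 13 | C10 ethylene ketal of 16 | CC1(CC[C@@H]2[C@H]([C@H]3C(=O)CC[C@]3(C)[C@H](CC(C)C)c3c(O)cc(O)cc3O)C2(C)C)OCCO1
F8 | step 13 | C10 ethylene ketal of 17 | CC1(CC[C@@H]2[C@H]([C@H]3C(=O)CC[C@]3(C)[C@H](CC(C)C)c3c(O)c(C=O)c(O)c(C=O)c3O)C2(C)C)OCCO1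
A1 | alternative 1 | aromadendr-1(10)-ene carrying at C4 the (1S)-1-(3,5-diformyl-2,4,6-trihydroxyphenyl)-3-methylbutyl group (C1=C10 olefin in place of the two ketone carbonyls of 17) | CC3CC[C@@H]1[C@H]([C@H]2C=3CC[C@]2(C)[C@H](CC(C)C)c2c(O)c(C=O)c(O)c(C=O)c2O)C1(C)C
A2 | alternative 2 | 2-[(1S,3R)-2,2-dimethyl-3-(3-oxobutyl)cyclopropyl]-3-methylcyclopent-2-en-1-one | CC(=O)CC[C@@H]1[C@H](C2=C(C)CCC2=O)C1(C)C
A3 | alternative 2 | 2-[(1S,3R)-2,2-dimethyl-3-(3-oxobutyl)cyclopropyl]-3-methyl-1-[(E)-2-methyl-4-[2,4,6-tris(benzyloxy)phenyl]but-3-en-2-yl]cyclopent-2-en-1-ol (C1 epimer with the allyl group on the face that becomes the C4–C9' side) | CC(=O)CC[C@@H]1[C@H](C2=C(C)CC[C@@]2(O)C(C)(C)/C=C/c2c(OCc3ccccc3)cc(OCc3ccccc3)cc2OCc2ccccc2)C1(C)C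
A4 | alternative 3 | α-cyclopropyl α-diazo ketone, 4-[(1R,3S)-3-[1-diazo-5,8-dimethyl-2-oxo-6-[2,4,6-tris(benzyloxy)phenyl]nonyl]-2,2-dimethylcyclopropyl]butan-2-one with the C4–H and C9' configurations of 17 | CC(=O)CC[C@@H]1[C@H](C(=[N+]=[N-])C(=O)CC[C@H](C)[C@H](CC(C)C)c2c(OCc3ccccc3)cc(OCc3ccccc3)cc2OCc2ccccc2)C1(C)C
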